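All runs come from a simulation on assumed constants, and the scatter is random.

Delta, charged with more L (the reagent) than beta, has lost more of its G (the substrate) by the last reading, 57.0% against 45.8%. In the proposed steps G and L join to Z, Z gives the product D with Q, L goes over to E, and Q holds L as X.

all flasks: G 0.020 M

| flask | L | remark | time |
|---|---|---|---|
| beta | 0.015 M | run made earlier |  |
| delta | 0.021 M | run made earlier |  |
| south-east | 0.0160 M |  | 30 h |
| north-east | 0.0120 M |  | 30 h |

| run | time / h | G / % | D / % |
|---|---|---|---|
| beta | 1.50 | 53.6 | 3.6 |
| beta | 2.50 | 54.1 | 5.6 |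
| beta | 4.00 | 55.2 | 11.8 |
| beta | 6.00 | 55.3 | 17.2 |
| beta | 10.0 | 56.4 | 25.7 |
| beta | 15.0 | 54.8 | 28.8 |
| beta | 20.0 | 54.2 | 30.7 |
| delta | 1.50 | 40.3 | 4.7 |
| delta | 2.50 | 41.3 | 11.3 |
| delta | 4.00 | 41.9 | 15.0 |
| delta | 6.00 | 41.6 | 20.4 |
| delta | 10.0 | 41.0 | 30.1 |
| delta | 15.0 | 44.3 | 36.2 |
| delta | 20.0 | 43.0 | 38.8 |

(readings scatter by 1 percentage point)

* part of the G that has reacted at the end, south-east
* part of the G that has reacted at the end, north-east
* what raising the concentration of L from its lowest to its highest value here does to the part of the G that has reacted (changes below 5 percentage points count as none) (it falls / no change / it rises)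

- Q is meant together with its X
- steps that have been proposed: Z <-> D + Q; L <-> E; G + L <-> Z; L + Q <-> X

You can count turnovers here. Beta's last reading gives 0.611 as the take, the G reacted per L charged, and delta's gives 0.543. Multiplying beta's take by the L charged and dividing by the G charged, I reckon 48.9% south-east and 36.6% north-east. The forecast, “ignoring any L held as E, which these runs cannot separate”, gives slightly different numbers: 47% south-east, 38% north-east, and for the trend, it rises.

The flask gives 47.3% south-east and 38.5% north-east, and it rises by 8.8 percentage points.

    Z ⇌ D + Q (K = 0.0180 M, k = 0.00140 min⁻¹)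
    L ⇌ E (K = 3.60, k = 0.00160 min⁻¹)
    G + L ⇌ Z (K = 170 M⁻¹, k = 1.70 M⁻¹ min⁻¹)
    L + Q ⇌ X, settled at all times (K = 59.0 M⁻¹)

South-east ends 8.8 points above north-east because it was charged more L. Reckoned back, the take is 0.591 south-east and 0.641 north-east. North-east ends with L as the limiting reagent, 7.8% of its charge free against 62% of the charged G, and the running short of L is part of why north-east stops at 38.5%: with L held at its charge, that flask reaches 86.8%. The way to E costs north-east 10 points, yet steps without it still fit the readings with a misfit of 1.1 scatter units, so those readings do not show it apart.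

With 0.0048 M of L in north-east's neighbour, the take gives 14.7%; that flask reaches 17.7%, a take of 0.739.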